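**Retrosynthetic overview**
- The target is reached by O-debenzylation of its 7-O-benzyl ether. Rings A and B are bought as benzene rings; only the γ-pyranone ring C is built.
- Key disconnection: ring C is cut at all three bonds of C2 (C2–C1' to the aryl ring, C2–O1, C2–C3). This gives 5-bromo-1,2,3-trimethoxybenzene, carbon monoxide and 4-O-benzyl-2-hydroxy-5-methoxyacetophenone. In the forward direction this is a Pd-catalysed carbonylative three-component annulation: CO becomes C2, and the C2–C1' bond is made by CO insertion into the aryl–Pd bond.
- Enabling feature: C2 of the pyranone is an acyl-level carbon flanked by ring oxygen O1 and by C3, which is α to the C4 ketone. O1 and C3 already exist as the phenolic OH and the acetyl CH3, ortho to each other on ring A, so one aroyl unit can be taken up on O, passed to C and then condensed into the ring.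
- The acetophenone comes from 4-methoxyresorcinol by C-acetylation (ortho to one OH, para to the other) and selective benzylation of the non-chelated OH.
- Order of ring formation: ring C only, closed in the key step; the final step just unmasks the 7-OH.

Key step: step 3

Remark: the target has no stereocentre, stereogenic axis or configurable double bond, so it is achiral and no stereocontrol is needed. 4-Methoxyresorcinol, 5-bromo-1,2,3-trimethoxybenzene and CO are taken as purchased.

**Step 1**
Reactants: 1 4-methoxybenzene-1,3-diol (4-methoxyresorcinol)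
Product: 2 1-(2,4-dihydroxy-5-methoxyphenyl)ethan-1-one
Conditions: AcOH (1.2 equiv), BF3·OEt2 (as solvent), 85 °C; aq. NaOAc work-up
Reagents that add atoms: acetic acid, CC(=O)O
Why: Friedel–Crafts C-acylation of a resorcinol (Nencki-type, BF3-promoted); C6 of 1, ortho to one OH and para to the other, is the most activated and least hindered site, and the chelated ketone formed deactivates the ring against a second acylation.

**Step 2**
Reactants: 2 1-(2,4-dihydroxy-5-methoxyphenyl)ethan-1-one
Product: 3 1-[4-(benzyloxy)-2-hydroxy-5-methoxyphenyl]ethan-1-one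
Conditions: BnBr (1.05 equiv), K2CO3 (1.1 equiv), acetone, reflux
Reagents that add atoms: benzyl bromide, BrCc1ccccc1
Why: Williamson ether synthesis; the 2-OH is held in an intramolecular hydrogen bond to the acetyl C=O, so the free and more acidic 4-OH (para to the acyl group) should be alkylated selectively by one equivalent of BnBr.

**Step 3**
Reactants: 3 1-[4-(benzyloxy)-2-hydroxy-5-methoxyphenyl]ethan-1-one; 4 5-bromo-1,2,3-trimethoxybenzene (1.2 equiv); 5 carbon monoxide
Product: 8 7-(benzyloxy)-6-methoxy-2-(3,4,5-trimethoxyphenyl)-4H-chromen-4-one, via aryl ester 6 (not isolated), via 1,3-diketone 7 (not isolated)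
Conditions: [Pd(cinnamyl)Cl]2 (1 mol %), dppb (2 mol %), DBU (3 equiv), CO (10 bar), DMSO, 120 °C
Reagents that add atoms: none
Why: Pd-catalysed carbonylative three-component annulation of an aryl bromide, CO and a 2-hydroxyacetophenone, a known flavone-forming reaction type: Pd(0) adds oxidatively to the C–Br bond of 4, CO inserts into the aryl–Pd bond (this creates the C1'–C2 bond, the CO carbon becoming C2), and the aroyl–Pd species is captured by the DBU-generated phenoxide of 3 to give ester 6. DBU then drives the Baker–Venkataraman O→C acyl shift through the acetyl enolate (C2–C3 bond) to diketone 7, which closes the pyranone ring by 6-exo-trig attack of the phenol oxygen on the aryl ketone carbonyl followed by loss of water (C2–O1 bond). The closest known reaction types are the Pd-catalysed aryloxycarbonylation of aryl halides and the classical Baker–Venkataraman/cyclodehydration flavone synthesis, merged here in one pot. No stereocentre is formed. The step needs chemoselectivity: carbonylative rather than direct coupling (secured by CO pressure and the chelating dppb ligand) and acylation at a single oxygen (secured by the benzyl cap on the 4-OH, which leaves the 2-OH as the only acidic O–H); O- and C-acylation of 3 converge on the same diketone 7, and 7 can cyclise in one sense only because a single phenol sits ortho to the diketone. Any 7 that persists should be convertible to 8 by briefly warming the crude mixture with catalytic acid before work-up.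

**Step 4**
Reactants: 8 7-(benzyloxy)-6-methoxy-2-(3,4,5-trimethoxyphenyl)-4H-chromen-4-one
Product: 9 Prosogerin D, 7-hydroxy-6-methoxy-2-(3,4,5-trimethoxyphenyl)-4H-chromen-4-one
Conditions: H2 (1 atm), 10% Pd/C, EtOAc–MeOH, rt
Reagents that add atoms: none
Why: catalytic hydrogenolysis of an aryl benzyl ether; at 1 atm and room temperature the benzylic C–O bond should be cleaved much faster than the cross-conjugated C2=C3 bond of the flavone is reduced, and the four methyl ethers are inert.

**Compound list**
1 | 4-methoxybenzene-1,3-diol (4-methoxyresorcinol) | COc1ccc(O)cc1O | starting material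
2 | 1-(2,4-dihydroxy-5-methoxyphenyl)ethan-1-one | CC(=O)c1cc(OC)c(O)cc1O | intermediate
3 | 1-[4-(benzyloxy)-2-hydroxy-5-methoxyphenyl]ethan-1-one | CC(=O)c1cc(OC)c(OCc2ccccc2)cc1O | intermediate
4 | 5-bromo-1,2,3-trimethoxybenzene | COc1cc(Br)cc(OC)c1OC | starting material
5 | carbon monoxide | [C-]#[O+] | starting material
6 | 2-acetyl-5-(benzyloxy)-4-methoxyphenyl 3,4,5-trimethoxybenzoate (not isolated) | CC(=O)c1cc(OC)c(OCc2ccccc2)cc1OC(=O)c1cc(OC)c(OC)c(OC)c1 | intermediate
7 | 1-[4-(benzyloxy)-2-hydroxy-5-methoxyphenyl]-3-(3,4,5-trimethoxyphenyl)propane-1,3-dione (not isolated) | COc1cc(C(=O)CC(=O)c2cc(OC)c(OC)c(OC)c2)c(O)cc1OCc1ccccc1 | intermediate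
8 | 7-(benzyloxy)-6-methoxy-2-(3,4,5-trimethoxyphenyl)-4H-chromen-4-one | COc1cc2c(=O)cc(-c3cc(OC)c(OC)c(OC)c3)oc2cc1OCc1ccccc1 | intermediate
9 | Prosogerin D, 7-hydroxy-6-methoxy-2-(3,4,5-trimethoxyphenyl)-4H-chromen-4-one | COc1cc2c(=O)cc(-c3cc(OC)c(OC)c(OC)c3)oc2cc1O | target

Total step count: 4. Longest linear sequence: 4 steps (1 → 2 → 3 → 8 → 9); 4 and 5 enter at step 3.

**Steps most likely to fail**

Step 3. Oxidative addition of the electron-rich bromide may be slow, so the catalyst may decay under CO before turnover. The sequence may also stall after O-aroylation, leaving acyl shift and ring closure incomplete. The fallback makes the same C2–C1' bond by C–H arylation of a preformed pyranone instead of by carbonylation. It sets out from 3. Condensation with N,N-dimethylformamide dimethyl acetal (toluene, 100 °C) should give the enaminone (E)-1-[4-(benzyloxy)-2-hydroxy-5-methoxyphenyl]-3-(dimethylamino)prop-2-en-1-one F1. Conc. HCl in CH2Cl2 at 40 °C should close it to 7-(benzyloxy)-6-methoxy-4H-chromen-4-one F2. A Pd(II)-catalysed oxidative boron-Heck arylation of F2 at C2 with (3,4,5-trimethoxyphenyl)boronic acid (COc1cc(B(O)O)cc(OC)c1OC; Pd(TFA)2 cat., DDQ as terminal oxidant, cat. KNO2, AcOH–DMSO, about 70 °C) should then give 8, where the route is rejoined.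

Step 4. The C2=C3 bond may be saturated in competition with debenzylation, or the hydrogenolysis may stall through catalyst poisoning by sulfur residues carried over from the DMSO of step 3. The fallback replaces hydrogenolytic protection by acid-labile protection. It sets out from 2. MOMCl and i-Pr2NEt in CH2Cl2 at 0 °C should give, under the same chelation control as in step 2, 1-[2-hydroxy-5-methoxy-4-(methoxymethoxy)phenyl]ethan-1-one F3. The carbonylative annulation of step 3 with 4 and 5 should then pass through the ester 2-acetyl-4-methoxy-5-(methoxymethoxy)phenyl 3,4,5-trimethoxybenzoate F4 and the diketone 1-[2-hydroxy-5-methoxy-4-(methoxymethoxy)phenyl]-3-(3,4,5-trimethoxyphenyl)propane-1,3-dione F5, neither isolated, to 6-methoxy-7-(methoxymethoxy)-2-(3,4,5-trimethoxyphenyl)-4H-chromen-4-one F6. HCl in MeOH at 50 °C should remove the acetal and give 9 directly.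

Step 1. O-acetylation and double acylation may compete with mono-C-acylation, attack may occur at the position between the two hydroxyls, and the electron-rich arene may decompose oxidatively in the hot Lewis acid. The fallback is a Houben–Hoesch acylation with a nitrile, which stops at the mono-adduct because the iminium salt precipitates and is deactivated. It sets out from 1. MeCN, cat. ZnCl2 and dry HCl in Et2O at 0 °C should give 1-(2,4-dihydroxy-5-methoxyphenyl)ethan-1-iminium chloride F7, and boiling in water should hydrolyse it to 2.

**Further compounds**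
F1 | step 3 | (E)-1-[4-(benzyloxy)-2-hydroxy-5-methoxyphenyl]-3-(dimethylamino)prop-2-en-1-one | CN(C)/C=C/C(=O)c1cc(OC)c(OCc2ccccc2)cc1O
F2 | step 3 | 7-(benzyloxy)-6-methoxy-4H-chromen-4-one | COc1cc2c(=O)ccoc2cc1OCc1ccccc1
F3 | step 4 | 1-[2-hydroxy-5-methoxy-4-(methoxymethoxy)phenyl]ethan-1-one | CC(=O)c1cc(OC)c(OCOC)cc1O
F4 | step 4 | 2-acetyl-4-methoxy-5-(methoxymethoxy)phenyl 3,4,5-trimethoxybenzoate | CC(=O)c1cc(OC)c(OCOC)cc1OC(=O)c1cc(OC)c(OC)c(OC)c1
F5 | step 4 | 1-[2-hydroxy-5-methoxy-4-(methoxymethoxy)phenyl]-3-(3,4,5-trimethoxyphenyl)propane-1,3-dione | COCOc1cc(O)c(C(=O)CC(=O)c2cc(OC)c(OC)c(OC)c2)cc1OC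
F6 | step 4 | 6-methoxy-7-(methoxymethoxy)-2-(3,4,5-trimethoxyphenyl)-4H-chromen-4-one | COCOc1cc2oc(-c3cc(OC)c(OC)c(OC)c3)cc(=O)c2cc1OC
F7 | step 1 | 1-(2,4-dihydroxy-5-methoxyphenyl)ethan-1-iminium chloride | CC(=[NH2+])c1cc(OC)c(O)cc1O.[Cl-]
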